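The route rests on cutting the two single bonds that flank the C3=C4 vinylene of the pyran ring: C2–C3, to the quaternary oxygen-bearing C2, and C4–C4a, to the aromatic carbon lying between C8a (ring oxygen) and C5 (phenethyl chain). Because C2 supports a stabilised tertiary α-aryloxy radical and C3/C4 carry only hydrogen, acetylene can be stitched between that radical and an ortho C–I bond in a single decarboxylative nickel/photoredox annulation. The precursor is an open-chain 2-(2-iodoaryloxy)-2-methylpropanoic acid that already carries the prenyl ether and the free 4-hydroxyphenethyl chain; iodine fixes where the ring fuses, and the annulation delivers the target directly.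

Key step: step 6

Remark on the chemistry: the target has no stereocentre, and the C3=C4 double bond sits in a six-membered ring and is necessarily cis, so no descriptor is needed. Atom labels follow 2H-chromene numbering (O1, C2, C3, C4, C4a, C5–C8, C8a). Compounds 1, 2, 4, 5 and 11 are taken as commercial.

Step 1
Reactants: 1 5-bromobenzene-1,3-diol; 2 ethyl 2-bromo-2-methylpropanoate
Product: 3 ethyl 2-(3-bromo-5-hydroxyphenoxy)-2-methylpropanoate
Conditions: 1 (3 equiv, excess recovered), 2 (1 equiv), K2CO3 (1.1 equiv), DMF, 70 °C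
Reagents that add atoms: none
Why: Williamson-type O-alkylation of a phenoxide with a tertiary α-bromo ester (the standard aryloxyisobutyrate synthesis); the diol is symmetric, so only mono- versus bis-alkylation must be controlled, and the excess of 1 should favour the mono-ether.

Step 2
Reactants: 3 ethyl 2-(3-bromo-5-hydroxyphenoxy)-2-methylpropanoate; 4 tert-butyldimethyl(4-vinylphenoxy)silane; 5 9-borabicyclo[3.3.1]nonane (9-BBN)
Product: 7 ethyl 2-[3-[2-[4-(tert-butyldimethylsilyloxy)phenyl]ethyl]-5-hydroxyphenoxy]-2-methylpropanoate, via alkylborane 6 (not isolated)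
Conditions: 4, 5 (1.1 equiv), THF, 0 °C to rt; then 3, Pd(OAc)2 (3 mol%), SPhos (6 mol%), K3PO4·H2O (3 equiv), THF, 60 °C
Reagents that add atoms: none
Why: Anti-Markovnikov hydroboration of the styrene followed by B-alkyl Suzuki–Miyaura coupling at the aryl bromide should form the CH2–CH2 link without any hydrogenation, and the solid phosphate base should spare the aryl silyl ether and the ester.

Step 3
Reactants: 7 ethyl 2-[3-[2-[4-(tert-butyldimethylsilyloxy)phenyl]ethyl]-5-hydroxyphenoxy]-2-methylpropanoate
Product: 8 ethyl 2-[3-[2-[4-(tert-butyldimethylsilyloxy)phenyl]ethyl]-5-hydroxy-2-iodophenoxy]-2-methylpropanoate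
Conditions: N-iodosuccinimide (1.05 equiv), MeCN, −10 to 0 °C, dark
Reagents that add atoms: N-iodosuccinimide, O=C1CCC(=O)N1I
Why: Electrophilic aromatic iodination in which the free hydroxyl, the strongest donor, should direct iodine to its para position, the carbon between the ether oxygen and the side chain; the silyloxy-substituted ring is far less activated.

Step 4
Reactants: 8 ethyl 2-[3-[2-[4-(tert-butyldimethylsilyloxy)phenyl]ethyl]-5-hydroxy-2-iodophenoxy]-2-methylpropanoate
Product: 9 ethyl 2-[3-[2-[4-(tert-butyldimethylsilyloxy)phenyl]ethyl]-2-iodo-5-(3-methylbut-2-enyloxy)phenoxy]-2-methylpropanoate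
Conditions: prenyl bromide (1.2 equiv), K2CO3 (1.5 equiv), acetone, rt to 40 °C
Reagents that add atoms: prenyl bromide (1-bromo-3-methylbut-2-ene), CC(C)=CCBr
Why: Williamson O-prenylation (SN2 at the primary allylic bromide) of the only free phenol; weak base in acetone should favour O- over C-alkylation and leave the silyl ether intact.

Step 5
Reactants: 9 ethyl 2-[3-[2-[4-(tert-butyldimethylsilyloxy)phenyl]ethyl]-2-iodo-5-(3-methylbut-2-enyloxy)phenoxy]-2-methylpropanoate
Product: 10 2-[3-[2-(4-hydroxyphenyl)ethyl]-2-iodo-5-(3-methylbut-2-enyloxy)phenoxy]-2-methylpropanoic acid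
Conditions: LiOH·H2O (6 equiv), THF/MeOH/H2O, 45 °C; then 1 M HCl to pH 3–4, 0 °C
Reagents that add atoms: lithium hydroxide, [Li+].[OH-]; water, O
Why: Saponification of the hindered ethyl ester and hydroxide-induced cleavage of the aryl silyl ether should occur in the same pot, while the aryl iodide and the prenyl ether are inert to aqueous base.

Step 6
Reactants: 10 2-[3-[2-(4-hydroxyphenyl)ethyl]-2-iodo-5-(3-methylbut-2-enyloxy)phenoxy]-2-methylpropanoic acid; 11 acetylene
Product: 12 4-[2-[2,2-dimethyl-7-(3-methylbut-2-enyloxy)-2H-chromen-5-yl]ethyl]phenol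
Conditions: Ir[dF(CF3)ppy]2(dtbbpy)PF6 (2 mol%), NiCl2·glyme (10 mol%), 4,4'-di-tert-butyl-2,2'-bipyridine (12 mol%), Cs2CO3 (1.0 equiv), acetylene (1 atm), DMSO (0.02 M), 450 nm LEDs, 25 °C
Reagents that add atoms: none
Why: Proposed new method: the excited trivalent-iridium photocatalyst oxidises the caesium carboxylate of 10, loss of CO2 gives the tertiary α-aryloxyalkyl radical at C2, and this adds to acetylene to form the C2–C3 bond and a rapidly inverting vinyl radical at C4, while zerovalent nickel inserts into the C4a–I bond. The vinyl radical is captured by the aryl-nickel centre of the same molecule, and reductive elimination from the resulting seven-membered oxanickelacycle forms the C4–C4a bond and closes the pyran ring, so the closure is a nickel-templated formal [4+2] annulation and not a radical attack on the arene. The closest known reaction types are the nickel/photoredox decarboxylative arylation of α-oxy acids and the three-component nickel/photoredox alkyl-arylation of terminal alkynes with tertiary radical precursors and aryl halides; new here are the tethering of both partners through the ether oxygen and the use of acetylene itself. No stereocentre is formed, and the cis geometry of C3=C4 is imposed by the ring because the vinyl radical inverts faster than it is trapped. The step needs regioselection between the two positions ortho to the ether oxygen (C4a versus C8), which the iodine at C4a secures, and chemoselection against direct aryl–alkyl coupling, which is disfavoured because it would give a four-membered benzoxete. The nucleophilic tertiary radical should ignore the electron-rich prenyl alkene, and with one equivalent of base the phenol should stay largely protonated.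

Compound list
1 | 5-bromobenzene-1,3-diol | Oc1cc(O)cc(Br)c1 | starting material
2 | ethyl 2-bromo-2-methylpropanoate | CCOC(=O)C(C)(C)Br | starting material
3 | ethyl 2-(3-bromo-5-hydroxyphenoxy)-2-methylpropanoate | CCOC(=O)C(C)(C)Oc1cc(O)cc(Br)c1 | intermediate
4 | tert-butyldimethyl(4-vinylphenoxy)silane | C=Cc1ccc(O[Si](C)(C)C(C)(C)C)cc1 | starting material
5 | 9-borabicyclo[3.3.1]nonane (9-BBN) | B1C2CCCC1CCC2 | starting material
6 | 9-[2-[4-(tert-butyldimethylsilyloxy)phenyl]ethyl]-9-borabicyclo[3.3.1]nonane | CC(C)(C)[Si](C)(C)Oc1ccc(CCB2C3CCCC2CCC3)cc1 | intermediate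
7 | ethyl 2-[3-[2-[4-(tert-butyldimethylsilyloxy)phenyl]ethyl]-5-hydroxyphenoxy]-2-methylpropanoate | CCOC(=O)C(C)(C)Oc1cc(O)cc(CCc2ccc(O[Si](C)(C)C(C)(C)C)cc2)c1 | intermediate
8 | ethyl 2-[3-[2-[4-(tert-butyldimethylsilyloxy)phenyl]ethyl]-5-hydroxy-2-iodophenoxy]-2-methylpropanoate | CCOC(=O)C(C)(C)Oc1cc(O)cc(CCc2ccc(O[Si](C)(C)C(C)(C)C)cc2)c1I | intermediate
9 | ethyl 2-[3-[2-[4-(tert-butyldimethylsilyloxy)phenyl]ethyl]-2-iodo-5-(3-methylbut-2-enyloxy)phenoxy]-2-methylpropanoate | CCOC(=O)C(C)(C)Oc1cc(OCC=C(C)C)cc(CCc2ccc(O[Si](C)(C)C(C)(C)C)cc2)c1I | intermediate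
10 | 2-[3-[2-(4-hydroxyphenyl)ethyl]-2-iodo-5-(3-methylbut-2-enyloxy)phenoxy]-2-methylpropanoic acid | CC(C)=CCOc1cc(CCc2ccc(O)cc2)c(I)c(OC(C)(C)C(=O)O)c1 | intermediate
11 | acetylene | C#C | starting material
12 | 4-[2-[2,2-dimethyl-7-(3-methylbut-2-enyloxy)-2H-chromen-5-yl]ethyl]phenol | CC(C)=CCOc1cc(CCc2ccc(O)cc2)c2c(c1)OC(C)(C)C=C2 | target

Total step count: 6
Longest linear sequence: 6 steps (1 → 3 → 7 → 8 → 9 → 10 → 12)

Steps most likely to fail

Step 6 (proposed new method). The tertiary radical may be oxidised or held by nickel before it meets acetylene, acetylene may oligomerise on zerovalent nickel, the vinyl radical may abstract hydrogen before it is trapped, or the free phenol may quench the photocatalyst. The fallback uses known chemistry and closes the pyran ring by ring-closing metathesis. It sets out from 9. Stille coupling with tributyl(vinyl)stannane (Pd(PPh3)4, toluene, 100 °C) would give the vinylarene ester ethyl 2-[3-[2-[4-(tert-butyldimethylsilyloxy)phenyl]ethyl]-2-ethenyl-5-(3-methylbut-2-enyloxy)phenoxy]-2-methylpropanoate F1. Reduction with i-Bu2AlH (CH2Cl2, −78 °C) would give the aldehyde 2-[3-[2-[4-(tert-butyldimethylsilyloxy)phenyl]ethyl]-2-ethenyl-5-(3-methylbut-2-enyloxy)phenoxy]-2-methylpropanal F2. Wittig methylenation (Ph3P=CH2, THF, 0 °C) would give the diene tert-butyl-[4-[2-[2-ethenyl-3-(2-methylbut-3-en-2-yloxy)-5-(3-methylbut-2-enyloxy)phenyl]ethyl]phenoxy]dimethylsilane F3. Ring-closing metathesis with the second-generation Grubbs catalyst (CH2Cl2, 40 °C) should close C3=C4 to the silyl ether tert-butyl-[4-[2-[2,2-dimethyl-7-(3-methylbut-2-enyloxy)-2H-chromen-5-yl]ethyl]phenoxy]dimethylsilane F4. Bu4NF (THF, 0 °C) would then remove the silyl group and come back to the route at 12.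

Step 3. Iodination may go ortho to the hydroxyl (between OH and the side chain) or proceed twice, because the para site is flanked by the tertiary ether and the side chain. The fallback brings the halogen in as bromine with a smaller, para-selective electrophile and exchanges it later. It sets out from 7. Bu4NBr3 (CH2Cl2/MeOH, 0 °C) would give the bromophenol ethyl 2-[2-bromo-3-[2-[4-(tert-butyldimethylsilyloxy)phenyl]ethyl]-5-hydroxyphenoxy]-2-methylpropanoate F5. Prenylation as in step 4 would give the bromo prenyl ether ethyl 2-[2-bromo-3-[2-[4-(tert-butyldimethylsilyloxy)phenyl]ethyl]-5-(3-methylbut-2-enyloxy)phenoxy]-2-methylpropanoate F6. Copper-catalysed aromatic halogen exchange (CuI, NaI, trans-N,N'-dimethylcyclohexane-1,2-diamine, dioxane, 110 °C) would convert the bromide into the iodide and come back to the route at 9.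

Step 2. The aryl silyl ether may be lost under the basic coupling conditions, oxidative addition into the electron-rich bromophenoxide may be slow, and the alkylborane may undergo protodeboronation. The fallback replaces the alkylborane coupling by a Heck reaction and hydrogenation, at a stage where nothing else is reducible. It sets out from 3 and 4. Heck coupling (Pd(OAc)2, P(o-tol)3, Et3N, DMF, 100 °C) would give the stilbene ethyl 2-[3-[(E)-2-[4-(tert-butyldimethylsilyloxy)phenyl]ethenyl]-5-hydroxyphenoxy]-2-methylpropanoate F7. Hydrogenation (H2, 1 atm, Pd/C, EtOAc, rt) would then come back to the route at 7.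

Further compounds
F1 | step 6 | ethyl 2-[3-[2-[4-(tert-butyldimethylsilyloxy)phenyl]ethyl]-2-ethenyl-5-(3-methylbut-2-enyloxy)phenoxy]-2-methylpropanoate | CCOC(=O)C(C)(C)Oc1cc(OCC=C(C)C)cc(CCc2ccc(O[Si](C)(C)C(C)(C)C)cc2)c1C=C
F2 | step 6 | 2-[3-[2-[4-(tert-butyldimethylsilyloxy)phenyl]ethyl]-2-ethenyl-5-(3-methylbut-2-enyloxy)phenoxy]-2-methylpropanal | O=CC(C)(C)Oc1cc(OCC=C(C)C)cc(CCc2ccc(O[Si](C)(C)C(C)(C)C)cc2)c1C=C
F3 | step 6 | tert-butyl-[4-[2-[2-ethenyl-3-(2-methylbut-3-en-2-yloxy)-5-(3-methylbut-2-enyloxy)phenyl]ethyl]phenoxy]dimethylsilane | C=CC(C)(C)Oc1cc(OCC=C(C)C)cc(CCc2ccc(O[Si](C)(C)C(C)(C)C)cc2)c1C=C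
F4 | step 6 | tert-butyl-[4-[2-[2,2-dimethyl-7-(3-methylbut-2-enyloxy)-2H-chromen-5-yl]ethyl]phenoxy]dimethylsilane | CC(C)=CCOc1cc(CCc2ccc(O[Si](C)(C)C(C)(C)C)cc2)c2c(c1)OC(C)(C)C=C2
F5 | step 3 | ethyl 2-[2-bromo-3-[2-[4-(tert-butyldimethylsilyloxy)phenyl]ethyl]-5-hydroxyphenoxy]-2-methylpropanoate | CCOC(=O)C(C)(C)Oc1cc(O)cc(CCc2ccc(O[Si](C)(C)C(C)(C)C)cc2)c1Br
F6 | step 3 | ethyl 2-[2-bromo-3-[2-[4-(tert-butyldimethylsilyloxy)phenyl]ethyl]-5-(3-methylbut-2-enyloxy)phenoxy]-2-methylpropanoate | CCOC(=O)C(C)(C)Oc1cc(OCC=C(C)C)cc(CCc2ccc(O[Si](C)(C)C(C)(C)C)cc2)c1Br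
F7 | step 2 | ethyl 2-[3-[(E)-2-[4-(tert-butyldimethylsilyloxy)phenyl]ethenyl]-5-hydroxyphenoxy]-2-methylpropanoate | CCOC(=O)C(C)(C)Oc1cc(O)cc(/C=C/c2ccc(O[Si](C)(C)C(C)(C)C)cc2)c1
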